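**Retrosynthetic overview**
- C2–aryl bond: the (2S) centre is set last, by enantioselective rhodium-catalysed 1,4-addition of a silyl-protected catechol boronic acid to an 8-substituted 7-hydroxychromone. No basic step follows.
- Chromone: rings A and C are built in one flask. A bis(silyloxy)diene undergoes [4+2] benzannulation with but-3-yn-2-one, and a formamide acetal then supplies the one carbon that closes the pyranone.
- The diene is the double silyl enol ether of a seven-membered β-keto lactone. Aromatisation expels the lactone oxygen and releases the (Z)-4-hydroxy-3-methylbut-2-enyl chain at C8.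
- Lactone: ring-closing metathesis of methallyl 2-allylacetoacetate. The seven-membered ring forces a cis olefin, which is the Z geometry of the target.
- Ring order: the sacrificial oxepinone first, then ring A and ring C together (the oxepinone opens). Ring B is bought.

Assumption: the SMILES is read as (2S) at C2 and Z at the side-chain olefin (CH2OH cis to the benzylic CH2). Racemic 1 is acceptable because its stereocentre is erased in step 3.

**Step 1**
Reactants: 1 ethyl 2-acetylpent-4-enoate (racemic); 2 2-methylprop-2-en-1-ol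
Product: 3 2-methylprop-2-en-1-yl 2-acetylpent-4-enoate (racemic)
Conditions: 2 (3 equiv), DMAP (0.3 equiv), toluene, 4 Å MS, 105–110 °C
Reagents that add atoms: none
Why: DMAP-catalysed transesterification of an enolisable β-keto ester, driven by removal of ethanol and held at or below 110 °C so that Carroll rearrangement of the new allylic β-keto ester does not start; the racemic α-centre is irrelevant because step 3 erases it.

**Step 2**
Reactants: 3 2-methylprop-2-en-1-yl 2-acetylpent-4-enoate
Product: 4 3-acetyl-6-methyl-4,7-dihydrooxepin-2(3H)-one (racemic)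
Conditions: second-generation Hoveyda–Grubbs catalyst (5 mol %), toluene (2 mM), 80 °C, argon sparge
Reagents that add atoms: none
Why: Ring-closing metathesis that initiates at the allyl olefin and closes on the methallyl olefin; a trisubstituted olefin inside a seven-membered ring can only be cis, so ring carbons C4 and C7 lie on the same side, which is the Z relationship between the benzylic CH2 and the CH2O of the target.

**Step 3**
Reactants: 4 3-acetyl-6-methyl-4,7-dihydrooxepin-2(3H)-one
Product: 5 6-methyl-2-(trimethylsilyloxy)-3-[1-(trimethylsilyloxy)ethenyl]-4,7-dihydrooxepine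
Conditions: TMSOTf (2.3 equiv), Et3N (2.6 equiv), Et2O, −10 → 10 °C; cold pentane extraction, used at once
Reagents that add atoms: trimethylsilyl trifluoromethanesulfonate, C[Si](C)(C)OS(=O)(=O)C(F)(F)F
Why: Soft double enolisation and O-silylation of a 1,3-dicarbonyl compound (the silyl triflate–amine route to 1,3-bis(silyloxy)-1,3-dienes), which removes the only stereocentre and leaves the ring olefin untouched; it is kept cold because the product is an allyl silyl ketene acetal that could undergo Ireland–Claisen ring contraction on heating.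

**Step 4**
Reactants: 5 6-methyl-2-(trimethylsilyloxy)-3-[1-(trimethylsilyloxy)ethenyl]-4,7-dihydrooxepine; 6 but-3-yn-2-one
Product: 10 7-hydroxy-8-[(2Z)-4-hydroxy-3-methylbut-2-en-1-yl]-4H-chromen-4-one, via bicyclic cycloadduct 7 (not isolated), via bis-silyl acetophenone 8 (not isolated), via enaminone 9 (not isolated)
Conditions: 6 (3 equiv), toluene (1 M), 0 → 25 °C, 16 h; evaporate excess 6; DMF-DMA (1.5 equiv), toluene, 80 °C, 3 h; AcOH–H2O–THF, 50 °C, 2 h (one flask)
Reagents that add atoms: N,N-dimethylformamide dimethyl acetal, COC(OC)N(C)C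
Why: Proposed new method: a Danishefsky–Brassard-type polar Diels–Alder benzannulation (closest known type: 1-alkoxy-1,3-bis(silyloxy)dienes plus acetylenic ketones or esters, giving 2,4-dioxygenated aryl carbonyl compounds with loss of the alkoxy group) is run on a cyclic ketene acetal, so the CH2 terminus attacks the alkyne β-carbon, the ketene-acetal carbon closes on the α-carbon (acetyl ortho to the ketal carbon, para to the enol silyl ether), and aromatisation of 7 expels the tethered alkoxide, which opens the oxepine, forms ring A and frees the side chain with its ring-derived Z geometry, after which enaminone formation and acid-induced addition–elimination by the ortho-phenol (standard chromone synthesis) close ring C in the same flask; no stereocentre is formed.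

**Step 5**
Reactants: 11 4-bromobenzene-1,2-diol
Product: 12 4-bromo-1,2-bis(tert-butyldimethylsilyloxy)benzene
Conditions: TBSCl (2.3 equiv), imidazole (4 equiv), DMF, 25 °C
Reagents that add atoms: tert-butyldimethylsilyl chloride, CC(C)(C)[Si](C)(C)Cl
Why: Imidazole-promoted silylation of both phenols; aryl TBS ethers survive lithiation and neutral aqueous rhodium catalysis and are removed by fluoride without acid or base.

**Step 6**
Reactants: 12 4-bromo-1,2-bis(tert-butyldimethylsilyloxy)benzene
Product: 13 [3,4-bis(tert-butyldimethylsilyloxy)phenyl]boronic acid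
Conditions: n-BuLi, THF, −78 °C; B(OiPr)3, −78 → 0 °C; 1 M HCl (1 equiv), H2O, 0 °C
Reagents that add atoms: triisopropyl borate, CC(C)OB(OC(C)C)OC(C)C; water, O
Why: Bromine–lithium exchange, borate trapping and mild hydrolysis; the aryllithium sits meta and para to the silyloxy groups, so no ortho O-to-C silyl migration is possible.

**Step 7**
Reactants: 10 7-hydroxy-8-[(2Z)-4-hydroxy-3-methylbut-2-en-1-yl]-4H-chromen-4-one; 13 [3,4-bis(tert-butyldimethylsilyloxy)phenyl]boronic acid
Product: 14 (2S)-2-[3,4-bis(tert-butyldimethylsilyloxy)phenyl]-7-hydroxy-8-[(2Z)-4-hydroxy-3-methylbut-2-en-1-yl]-2,3-dihydro-4H-chromen-4-one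
Conditions: 13 (3 equiv), [Rh(OH)(cod)]2 (2.5 mol %), (S)-MeO-F12-BIPHEP (5.5 mol %), toluene–THF–H2O, 25 °C, no added base
Reagents that add atoms: none
Why: Hayashi–Miyaura asymmetric 1,4-addition, in which the electron-poor (S)-biaryl diphosphine speeds insertion into the weakly electrophilic chromone and delivers the aryl group to the C2 face that gives (2S) (the same sense in which (S)-BINAP-type ligands give (S)-3-arylcyclohexanones, to be confirmed by CD), while the neutral medium at 25 °C prevents retro-oxa-Michael racemisation and leaves the unconjugated Z olefin alone.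

**Step 8**
Reactants: 14 (2S)-2-[3,4-bis(tert-butyldimethylsilyloxy)phenyl]-7-hydroxy-8-[(2Z)-4-hydroxy-3-methylbut-2-en-1-yl]-2,3-dihydro-4H-chromen-4-one
Product: 15 (2S)-2-(3,4-dihydroxyphenyl)-7-hydroxy-8-[(2Z)-4-hydroxy-3-methylbut-2-en-1-yl]-2,3-dihydro-4H-chromen-4-one
Conditions: HF·pyridine, THF–pyridine, 0 → 20 °C; pH 6 phosphate work-up
Reagents that add atoms: none
Why: Fluoride-driven cleavage of the aryl silyl ethers in a buffered, weakly acidic medium, which avoids both base-induced racemisation of a 4'-hydroxyflavanone (ring opening to the chalcone or quinone methide) and acid-induced cyclisation of the allylic alcohol onto the 7-OH.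

**Compound list**
1 | ethyl 2-acetylpent-4-enoate (racemic) | CCOC(=O)C(CC=C)C(C)=O | starting material
2 | 2-methylprop-2-en-1-ol | C=C(C)CO | starting material
3 | 2-methylprop-2-en-1-yl 2-acetylpent-4-enoate (racemic) | C=CCC(C(C)=O)C(=O)OCC(C)=C | intermediate
4 | 3-acetyl-6-methyl-4,7-dihydrooxepin-2(3H)-one (racemic, ring olefin cis) | CC(=O)C1CC=C(C)COC1=O | intermediate
5 | 6-methyl-2-(trimethylsilyloxy)-3-[1-(trimethylsilyloxy)ethenyl]-4,7-dihydrooxepine | C=C(O[Si](C)(C)C)C1=C(O[Si](C)(C)C)OCC(C)=CC1 | intermediate
6 | but-3-yn-2-one | CC(=O)C#C | starting material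
7 | 1-[3-methyl-6,9a-bis(trimethylsilyloxy)-2,5,7,9a-tetrahydro-1-benzoxepin-9-yl]ethanone (racemic) | CC(=O)C1=CCC(O[Si](C)(C)C)=C2CC=C(C)COC12O[Si](C)(C)C | intermediate (not isolated)
8 | 1-{3-[(2Z)-4-hydroxy-3-methylbut-2-en-1-yl]-2,4-bis(trimethylsilyloxy)phenyl}ethanone | CC(=O)c1ccc(O[Si](C)(C)C)c(C/C=C(/C)CO)c1O[Si](C)(C)C | intermediate (not isolated)
9 | (2E)-1-{2,4-dihydroxy-3-[(2Z)-4-hydroxy-3-methylbut-2-en-1-yl]phenyl}-3-(dimethylamino)prop-2-en-1-one | CN(C)/C=C/C(=O)c1ccc(O)c(C/C=C(/C)CO)c1O | intermediate (not isolated)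
10 | 7-hydroxy-8-[(2Z)-4-hydroxy-3-methylbut-2-en-1-yl]-4H-chromen-4-one | C/C(=C/Cc1c(O)ccc2c1OC=CC2=O)CO | intermediate
11 | 4-bromobenzene-1,2-diol | Oc1ccc(Br)cc1O | starting material
12 | 4-bromo-1,2-bis(tert-butyldimethylsilyloxy)benzene | CC(C)(C)[Si](C)(C)Oc1ccc(Br)cc1O[Si](C)(C)C(C)(C)C | intermediate
13 | [3,4-bis(tert-butyldimethylsilyloxy)phenyl]boronic acid | CC(C)(C)[Si](C)(C)Oc1ccc(B(O)O)cc1O[Si](C)(C)C(C)(C)C | intermediate
14 | (2S)-2-[3,4-bis(tert-butyldimethylsilyloxy)phenyl]-7-hydroxy-8-[(2Z)-4-hydroxy-3-methylbut-2-en-1-yl]-2,3-dihydro-4H-chromen-4-one | C/C(=C/Cc1c(O)ccc2c1O[C@H](c1ccc(O[Si](C)(C)C(C)(C)C)c(O[Si](C)(C)C(C)(C)C)c1)CC2=O)CO | intermediate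
15 | (2S)-2-(3,4-dihydroxyphenyl)-7-hydroxy-8-[(2Z)-4-hydroxy-3-methylbut-2-en-1-yl]-2,3-dihydro-4H-chromen-4-one | C/C(=C/Cc1c(O)ccc2c1O[C@H](c1ccc(O)c(O)c1)CC2=O)CO | target

**Total step count:** 8. **Longest linear sequence:** 6 (steps 1, 2, 3, 4, 7, 8).

**Three steps most likely to fail**

Step 4.
- Diene 5 is an allyl silyl ketene acetal held in a boat. If the cycloaddition needs heat, Ireland–Claisen ring contraction to a vinylcyclopropane silyl ester can win.
- Cycloadduct 7 could also lose silanolate instead of the alkoxide and end as a 2,5-dihydro-1-benzoxepine.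
- DMF-DMA may O-methylate the para-phenol.

The fallback sets out from 4 and comes back at 9. It gives up the cyclic ketene acetal for the acyclic diene class on which this benzannulation is established. DMAP-catalysed methanolysis of 4 opens the lactone to methyl (4Z)-2-acetyl-6-hydroxy-5-methylhex-4-enoate F1. TMSOTf/Et3N (3.4 equiv each) gives 1-methoxy-1,3-bis(trimethylsilyloxy)-2-[(2Z)-3-methyl-4-(trimethylsilyloxy)but-2-en-1-yl]buta-1,3-diene F2, which carries no O-allyl ketene acetal and can be heated. Cycloaddition with 6 in toluene at 80 °C, with loss of the methoxy group, gives 1-{3-[(2Z)-3-methyl-4-(trimethylsilyloxy)but-2-en-1-yl]-2,4-bis(trimethylsilyloxy)phenyl}ethanone F3. DMF-DMA converts F3 into enaminone 9, and the route continues to 10 as written.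

Step 2.
- A seven-membered lactone must close through the disfavoured s-cis ester rotamer and onto a 1,1-disubstituted olefin.
- The enolisable, chelating β-dicarbonyl unit can sequester the ruthenium carbene, so dimers may dominate.

The fallback sets out from 2 and comes back at 4. It changes the order of bond formation, so that the metathesis substrate is a plain ester and the acetyl group arrives afterwards. Compound 2 is acylated with pent-4-enoyl chloride (Et3N, CH2Cl2) to give 2-methylprop-2-en-1-yl pent-4-enoate F4. Ring-closing metathesis at high dilution gives 6-methyl-4,7-dihydrooxepin-2(3H)-one F5. Claisen-type C-acetylation of its lithium enolate (LiHMDS, 2.1 equiv, THF, −78 °C, then 1-acetylimidazole) gives 4.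

Step 7.
- The free 7-OH (acidic and electron-releasing) and the allylic alcohol may slow insertion.
- Protodeboronation of the electron-rich boronic acid could then outrun the addition.

The fallback sets out from 10 and comes back at 15. It removes the acidic groups and changes the catalytic manifold to a cationic aryl complex of divalent palladium. TBSCl/imidazole converts 10 into 7-(tert-butyldimethylsilyloxy)-8-[(2Z)-4-(tert-butyldimethylsilyloxy)-3-methylbut-2-en-1-yl]-4H-chromen-4-one F6, which also excludes a Wacker-type cyclisation of an ortho-allylphenol. Conjugate addition of 13 with Pd(OCOCF3)2, (R)-t-BuPyOx, NH4PF6 and H2O in ClCH2CH2Cl at 60 °C gives (2S)-2-[3,4-bis(tert-butyldimethylsilyloxy)phenyl]-7-(tert-butyldimethylsilyloxy)-8-[(2Z)-4-(tert-butyldimethylsilyloxy)-3-methylbut-2-en-1-yl]-2,3-dihydro-4H-chromen-4-one F7. The ligand antipode is chosen by analogy with cyclic enones. HF·pyridine, as in step 8, removes all four silyl groups and gives 15.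

**Further compounds**
F1 | step 4 | methyl (4Z)-2-acetyl-6-hydroxy-5-methylhex-4-enoate (racemic) | COC(=O)C(C/C=C(/C)CO)C(C)=O
F2 | step 4 | 1-methoxy-1,3-bis(trimethylsilyloxy)-2-[(2Z)-3-methyl-4-(trimethylsilyloxy)but-2-en-1-yl]buta-1,3-diene | C=C(O[Si](C)(C)C)C(C/C=C(/C)CO[Si](C)(C)C)=C(OC)O[Si](C)(C)C
F3 | step 4 | 1-{3-[(2Z)-3-methyl-4-(trimethylsilyloxy)but-2-en-1-yl]-2,4-bis(trimethylsilyloxy)phenyl}ethanone | CC(=O)c1ccc(O[Si](C)(C)C)c(C/C=C(/C)CO[Si](C)(C)C)c1O[Si](C)(C)C
F4 | step 2 | 2-methylprop-2-en-1-yl pent-4-enoate | C=CCCC(=O)OCC(C)=C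
F5 | step 2 | 6-methyl-4,7-dihydrooxepin-2(3H)-one | CC1=CCCC(=O)OC1
F6 | step 7 | 7-(tert-butyldimethylsilyloxy)-8-[(2Z)-4-(tert-butyldimethylsilyloxy)-3-methylbut-2-en-1-yl]-4H-chromen-4-one | C/C(=C/Cc1c(O[Si](C)(C)C(C)(C)C)ccc2c1OC=CC2=O)CO[Si](C)(C)C(C)(C)C
F7 | step 7 | (2S)-2-[3,4-bis(tert-butyldimethylsilyloxy)phenyl]-7-(tert-butyldimethylsilyloxy)-8-[(2Z)-4-(tert-butyldimethylsilyloxy)-3-methylbut-2-en-1-yl]-2,3-dihydro-4H-chromen-4-one | C/C(=C/Cc1c(O[Si](C)(C)C(C)(C)C)ccc2c1O[C@H](c1ccc(O[Si](C)(C)C(C)(C)C)c(O[Si](C)(C)C(C)(C)C)c1)CC2=O)CO[Si](C)(C)C(C)(C)C
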